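**Strategy.** Ring A (C1–C2–C3–C4–C5–C10, halimane numbering) is treated as a Diels–Alder cyclohexene. C5 is trigonal in the target and C4 is made quaternary afterwards, so C2=C3–C4=C5 can be a diene and C1=C10 a vinyl dienophile on quaternary C9. One thermal intramolecular cycloaddition of an acyclic 1,7,9-decatriene forms C1–C2 and the ring-fusion bond C5–C10, closing rings A and B together and setting C10 from the C7–C9 stereocentres. The precursor is a linear triene diol. Its C8/C9 stereodiad comes from an enantioselective Ireland–Claisen rearrangement of a citronellol-derived allyl propionate. The residual C3=C4 alkene is later turned into the C4 quaternary centre by cyclopropanation and hydrogenolysis.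

Key step: step 13

Remark on numbering: halimane numbering is used for all intermediates: ring A = C1–C5 and C10, ring B = C5–C10; C4 carries C19H3 and C18H2OAc, C8 carries C17H3, C9 carries C20H3 and the chain C11–C12–C13(C16H3)–C14–C15.

Assumption: the two chiral controllers (step 6 and step 14) are taken to induce in the sense of their published models; both exist as either antipode, so a reversed sense would be met by the mirror-image controller with no other change.

Step 1
Reactants: 1 (R)-citronellol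
Product: 2 triisopropyl{[(3R)-3,7-dimethyloct-6-en-1-yl]oxy}silane
Conditions: i-Pr3SiCl, imidazole, DMF, 25 °C
Reagents that add atoms: chlorotriisopropylsilane, CC(C)[Si](Cl)(C(C)C)C(C)C
Why: Imidazole-promoted silylation of the primary alcohol; the chiral-pool stereocentre (future C13) is untouched and the arene-free, non-enolisable silyl ether carries C15 through all later steps.

Step 2
Reactants: 2 triisopropyl{[(3R)-3,7-dimethyloct-6-en-1-yl]oxy}silane
Product: 4 (4R)-4-methyl-6-[(triisopropylsilyl)oxy]hexanal, via ozonide 3 (not isolated)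
Conditions: O3, CH2Cl2, −78 °C; then PPh3, −78 → 25 °C
Reagents that add atoms: ozone, [O-][O+]=O
Why: Ozonolysis with reductive work-up cleaves the only alkene to the aldehyde whose carbon becomes C9; the remote stereocentre is unaffected.

Step 3
Reactants: 4 (4R)-4-methyl-6-[(triisopropylsilyl)oxy]hexanal
Product: 5 triisopropyl{[(3R)-3-methylhept-6-yn-1-yl]oxy}silane
Conditions: dimethyl (1-diazo-2-oxopropyl)phosphonate, K2CO3, MeOH, 0 → 25 °C
Reagents that add atoms: dimethyl (1-diazo-2-oxopropyl)phosphonate, COP(=O)(OC)C(=[N+]=[N-])C(C)=O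
Why: Seyferth–Gilbert homologation with the Ohira–Bestmann reagent converts the aldehyde into the terminal alkyne C9≡C10 under mild conditions that spare the silyl ether.

Step 4
Reactants: 5 triisopropyl{[(3R)-3-methylhept-6-yn-1-yl]oxy}silane
Product: 7 (2E,6R)-3,6-dimethyl-8-[(triisopropylsilyl)oxy]oct-2-en-1-ol, via alkenylalane 6 (not isolated)
Conditions: Me3Al, Cp2ZrCl2 (cat.), CH2Cl2, 0 → 25 °C; then n-BuLi, (CH2O)n, THF, 0 → 25 °C; aqueous HCl work-up
Reagents that add atoms: trimethylaluminium, C[Al](C)C; formaldehyde (as paraformaldehyde), C=O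
Why: Negishi zirconium-catalysed carboalumination adds CH3–Al syn across the terminal alkyne with methyl on the internal carbon, and the derived alanate is hydroxymethylated with retention, which fixes the (E)-trisubstituted alkene C9=C10.

Step 5
Reactants: 7 (2E,6R)-3,6-dimethyl-8-[(triisopropylsilyl)oxy]oct-2-en-1-ol; 8 propanoyl chloride
Product: 9 (2E,6R)-3,6-dimethyl-8-[(triisopropylsilyl)oxy]oct-2-en-1-yl propanoate
Conditions: pyridine, CH2Cl2, 0 °C
Reagents that add atoms: none
Why: Acylation of the primary allylic alcohol installs the propionate that supplies C7, C8 and C17.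

Step 6
Reactants: 9 (2E,6R)-3,6-dimethyl-8-[(triisopropylsilyl)oxy]oct-2-en-1-yl propanoate
Product: 11 (2R,3S,6R)-3-ethenyl-2,3,6-trimethyl-8-[(triisopropylsilyl)oxy]octanoic acid, via boron ketene acetal 10 (not isolated)
Conditions: (R,R)-2-bromo-1,3-bis{[3,5-bis(trifluoromethyl)phenyl]sulfonyl}-4,5-diphenyl-1,3,2-diazaborolidine, i-Pr2NEt, CH2Cl2, −78 → −20 °C; aqueous work-up
Reagents that add atoms: none
Why: Enantioselective Ireland–Claisen rearrangement through a chiral boron ketene acetal: soft enolisation should place the C8 methyl cis to O–B, and the [3,3] shift through a chair with that methyl and the C11 chain equatorial on the (E)-alkene sets the C8/C9 relationship (2R,3S), while the C2-symmetric controller selects the enantiotopic face.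

Step 7
Reactants: 11 (2R,3S,6R)-3-ethenyl-2,3,6-trimethyl-8-[(triisopropylsilyl)oxy]octanoic acid
Product: 12 (2R,3S,6R)-3-ethenyl-2,3,6-trimethyl-8-[(triisopropylsilyl)oxy]octan-1-ol
Conditions: LiAlH4, THF, 0 → 25 °C
Reagents that add atoms: none
Why: Hydride reduction of the carboxylic acid to the primary alcohol; neither stereocentre is at risk.

Step 8
Reactants: 12 (2R,3S,6R)-3-ethenyl-2,3,6-trimethyl-8-[(triisopropylsilyl)oxy]octan-1-ol
Product: 13 (2R,3S,6R)-3-ethenyl-2,3,6-trimethyl-8-[(triisopropylsilyl)oxy]octanal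
Conditions: Dess–Martin periodinane, NaHCO3, CH2Cl2, 0 → 25 °C
Reagents that add atoms: none
Why: Dess–Martin oxidation under buffered, non-basic conditions gives the α-branched C7 aldehyde without epimerising C8.

Step 9
Reactants: 13 (2R,3S,6R)-3-ethenyl-2,3,6-trimethyl-8-[(triisopropylsilyl)oxy]octanal
Product: 14 (2S)-2-[(2R,3S,6R)-3-ethenyl-3,6-dimethyl-8-(triisopropylsilyloxy)octan-2-yl]oxirane
Conditions: Me3S+ I−, n-BuLi, THF, −10 → 25 °C
Reagents that add atoms: trimethylsulfonium iodide, C[S+](C)C.[I-]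
Why: Corey–Chaykovsky epoxidation adds C6; the ylide should attack by the Felkin–Anh mode anti to the quaternary C9, giving mainly the C7 epimer with oxygen syn to the C8 methyl (C7 later becomes the ketone, so it only has to bias step 13).

Step 10
Reactants: 14 (2S)-2-[(2R,3S,6R)-3-ethenyl-3,6-dimethyl-8-(triisopropylsilyloxy)octan-2-yl]oxirane; 15 trimethyl(prop-2-yn-1-yloxy)silane
Product: 17 (5R,6R,7S,10R)-7-ethenyl-6,7,10-trimethyl-12-[(triisopropylsilyl)oxy]dodec-2-yne-1,5-diol, via trimethylsilyl ether 16 (not isolated)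
Conditions: 15, n-BuLi, THF, −78 °C; BF3·OEt2; then 14, −78 → −40 °C; aqueous HCl/MeOH work-up
Reagents that add atoms: none
Why: BF3-assisted opening of the terminal epoxide by the lithium acetylide (Yamaguchi alkynylation) occurs at the unhindered CH2 to form C5–C6, and the acidic work-up removes the O–SiMe3 group to free the C18 hydroxyl.

Step 11
Reactants: 17 (5R,6R,7S,10R)-7-ethenyl-6,7,10-trimethyl-12-[(triisopropylsilyl)oxy]dodec-2-yne-1,5-diol
Product: 18 (2E,5R,6R,7S,10R)-7-ethenyl-6,7,10-trimethyl-2-(tributylstannyl)-12-[(triisopropylsilyl)oxy]dodec-2-ene-1,5-diol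
Conditions: Bu3SnH, PdCl2(PPh3)2 (divalent palladium precatalyst), THF, 0 → 25 °C
Reagents that add atoms: tributyltin hydride, CCCC[SnH](CCCC)CCCC
Why: Palladium-catalysed syn-hydrostannation places tin on the alkyne carbon next to the propargylic oxygen (C4) and hydrogen on C5, so that C6 and the CH2OH group end up cis.

Step 12
Reactants: 18 (2E,5R,6R,7S,10R)-7-ethenyl-6,7,10-trimethyl-2-(tributylstannyl)-12-[(triisopropylsilyl)oxy]dodec-2-ene-1,5-diol; 19 bromoethene
Product: 20 (2Z,5R,6R,7S,10R)-2,7-diethenyl-6,7,10-trimethyl-12-[(triisopropylsilyl)oxy]dodec-2-ene-1,5-diol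
Conditions: Pd(PPh3)4 (zerovalent palladium), CuI, CsF, DMF, 45 °C
Reagents that add atoms: none
Why: Stille coupling, promoted by CuI and fluoride for the hindered stannane, replaces tin by vinyl with retention and gives the diene C2=C3–C4=C5 with the tether trans to the vinyl group.

Step 13
Reactants: 20 (2Z,5R,6R,7S,10R)-2,7-diethenyl-6,7,10-trimethyl-12-[(triisopropylsilyl)oxy]dodec-2-ene-1,5-diol
Product: 21 (5S,7R,8R,9S,10R,13R)-15-[(triisopropylsilyl)oxy]-19-norhalim-3-ene-7,18-diol
Conditions: toluene (high dilution), BHT, 190 °C, sealed tube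
Reagents that add atoms: none
Why: Thermal intramolecular Diels–Alder reaction of a 1,7,9-decatriene, a concerted suprafacial [4+2] in which the vinyl group on C9 (C1=C10) adds across the termini of the diene C2=C3–C4=C5. Ring A closes as the cyclohexene of the cycloaddition (bonds C1–C2 and C5–C10) and ring B closes at the same time through the four-carbon tether C6–C9, the C5–C10 bond becoming the ring fusion; the tether dictates the regiochemistry. The new stereocentre C10 is controlled by a chair-like forming ring B in which the C7 hydroxyl, the C8 methyl and the dienophile carbon C1 are equatorial and the C9 methyl is axial, which should place 10-H anti to the C9 methyl. C5 is also created (trans fusion expected as major, as drawn), but its configuration is erased when C5 becomes trigonal in step 19, so the cis-fused isomer from the same dienophile face converges. The only selectivity needed is therefore facial selectivity at the dienophile, which rests on the C7/C8 stereocentres and the equatorial preference of C1 next to quaternary C9; the C4=C5 geometry fixed in steps 11 and 12 keeps the tether at the outside position of the diene so the s-cis conformer is accessible. The unactivated partners need about 190 °C, where the gem-disubstituted C9 favours closure and the hydroxyls and silyl ether are stable.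

Step 14
Reactants: 21 (5S,7R,8R,9S,10R,13R)-15-[(triisopropylsilyl)oxy]-19-norhalim-3-ene-7,18-diol
Product: 22 (3R,4R,5S,7R,8R,9S,10R,13R)-15-[(triisopropylsilyl)oxy]-3,19-cyclohalimane-7,18-diol
Conditions: Et2Zn, CH2I2, DME, CH2Cl2, −10 °C; (4S,5S)-2-butyl-N,N,N',N'-tetramethyl-1,3,2-dioxaborolane-4,5-dicarboxamide (excess); −10 → 25 °C
Reagents that add atoms: diiodomethane, ICI
Why: Asymmetric Simmons–Smith cyclopropanation directed by the allylic zinc alkoxide bound to the tartramide-derived dioxaborolane; the controller should deliver CH2 to the face of C3=C4 anti to 10-H, overriding the weak ring bias and making the outcome independent of the C5 configuration (excess reagent covers the C7 hydroxyl).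

Step 15
Reactants: 22 (3R,4R,5S,7R,8R,9S,10R,13R)-15-[(triisopropylsilyl)oxy]-3,19-cyclohalimane-7,18-diol
Product: 23 (3R,4R,5S,7R,8R,9S,10R,13R)-7-hydroxy-15-[(triisopropylsilyl)oxy]-3,19-cyclohalimane-18-yl acetate
Conditions: Ac2O, pyridine, CH2Cl2, 0 °C
Reagents that add atoms: acetic anhydride, CC(=O)OC(C)=O
Why: The primary cyclopropylcarbinol is acetylated selectively over the secondary C7 hydroxyl, which is flanked by the C8 methyl and quaternary C9.

Step 16
Reactants: 23 (3R,4R,5S,7R,8R,9S,10R,13R)-7-hydroxy-15-[(triisopropylsilyl)oxy]-3,19-cyclohalimane-18-yl acetate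
Product: 24 (4R,5S,7R,8R,9S,10R,13R)-7-hydroxy-15-[(triisopropylsilyl)oxy]halimane-18-yl acetate
Conditions: H2 (3 atm), PtO2, AcOH, 25 °C
Reagents that add atoms: none
Why: Catalytic hydrogenolysis of the cyclopropane cleaves its least substituted bond (C3–C19), turning the cyclopropane methylene into the C19 methyl and leaving C4 quaternary with the configuration fixed in step 14.

Step 17
Reactants: 24 (4R,5S,7R,8R,9S,10R,13R)-7-hydroxy-15-[(triisopropylsilyl)oxy]halimane-18-yl acetate
Product: 25 (4R,5S,7R,8R,9S,10R,13R)-7,15-dihydroxyhalimane-18-yl acetate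
Conditions: HF·pyridine, THF, 0 → 25 °C
Reagents that add atoms: none
Why: Fluoride-mediated desilylation frees the C15 primary alcohol; the acetate and the secondary alcohol are unaffected.

Step 18
Reactants: 25 (4R,5S,7R,8R,9S,10R,13R)-7,15-dihydroxyhalimane-18-yl acetate
Product: 27 (4R,5S,8R,9S,10R,13R)-18-acetoxy-7-oxohalimane-15-oic acid, via keto aldehyde 26 (not isolated)
Conditions: CrO3, H2SO4, acetone/H2O, 0 °C
Reagents that add atoms: water, O
Why: Jones oxidation takes the primary alcohol through the aldehyde hydrate to the acid and the secondary alcohol to the C7 ketone in one operation; the acetate is stable and C8 keeps its equatorial-methyl configuration, which is expected to be the thermodynamically preferred one.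

Step 19
Reactants: 27 (4R,5S,8R,9S,10R,13R)-18-acetoxy-7-oxohalimane-15-oic acid
Product: 28 (4R,8R,9S,10S,13R)-18-acetoxy-7-oxohalim-5-en-15-oic acid
Conditions: IBX, DMSO/fluorobenzene, 70 °C
Reagents that add atoms: none
Why: IBX-mediated α,β-dehydrogenation of the ketone through its enol; because C9 is quaternary, ring unsaturation can enter only toward C5, which gives the C5=C6 enone and removes the C5 stereocentre.

**Compound list**

1 | (R)-citronellol, (3R)-3,7-dimethyloct-6-en-1-ol | C[C@H](CCC=C(C)C)CCO | starting material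
2 | triisopropyl{[(3R)-3,7-dimethyloct-6-en-1-yl]oxy}silane | C[C@H](CCC=C(C)C)CCO[Si](C(C)C)(C(C)C)C(C)C | intermediate
3 | ozonide (1,2,4-trioxolane) of 2 | CC1(C)OOC(CC[C@@H](C)CCO[Si](C(C)C)(C(C)C)C(C)C)O1 | intermediate
4 | (4R)-4-methyl-6-[(triisopropylsilyl)oxy]hexanal | O=CCC[C@@H](C)CCO[Si](C(C)C)(C(C)C)C(C)C | intermediate
5 | triisopropyl{[(3R)-3-methylhept-6-yn-1-yl]oxy}silane | C#CCC[C@@H](C)CCO[Si](C(C)C)(C(C)C)C(C)C | intermediate
6 | dimethyl[(1E,5R)-2,5-dimethyl-7-(triisopropylsilyloxy)hept-1-en-1-yl]alane | C/C(CC[C@@H](C)CCO[Si](C(C)C)(C(C)C)C(C)C)=C\[Al](C)C | intermediate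
7 | (2E,6R)-3,6-dimethyl-8-[(triisopropylsilyl)oxy]oct-2-en-1-ol | C/C(CC[C@@H](C)CCO[Si](C(C)C)(C(C)C)C(C)C)=C\CO | intermediate
8 | propanoyl chloride | CCC(Cl)=O | starting material
9 | (2E,6R)-3,6-dimethyl-8-[(triisopropylsilyl)oxy]oct-2-en-1-yl propanoate | CCC(=O)OC/C=C(\C)CC[C@@H](C)CCO[Si](C(C)C)(C(C)C)C(C)C | intermediate
10 | boron ketene acetal of 9 (C8 methyl cis to O–B; (R,R)-diazaborolidine on boron) | C/C=C(/OC/C=C(\C)CC[C@@H](C)CCO[Si](C(C)C)(C(C)C)C(C)C)OB1N(S(=O)(=O)c2cc(C(F)(F)F)cc(C(F)(F)F)c2)[C@H](c2ccccc2)[C@@H](c2ccccc2)N1S(=O)(=O)c1cc(C(F)(F)F)cc(C(F)(F)F)c1 | intermediate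
11 | (2R,3S,6R)-3-ethenyl-2,3,6-trimethyl-8-[(triisopropylsilyl)oxy]octanoic acid | OC(=O)[C@H](C)[C@@](C=C)(C)CC[C@@H](C)CCO[Si](C(C)C)(C(C)C)C(C)C | intermediate
12 | (2R,3S,6R)-3-ethenyl-2,3,6-trimethyl-8-[(triisopropylsilyl)oxy]octan-1-ol | OC[C@H](C)[C@@](C=C)(C)CC[C@@H](C)CCO[Si](C(C)C)(C(C)C)C(C)C | intermediate
13 | (2R,3S,6R)-3-ethenyl-2,3,6-trimethyl-8-[(triisopropylsilyl)oxy]octanal | O=C[C@H](C)[C@@](C=C)(C)CC[C@@H](C)CCO[Si](C(C)C)(C(C)C)C(C)C | intermediate
14 | (2S)-2-[(2R,3S,6R)-3-ethenyl-3,6-dimethyl-8-(triisopropylsilyloxy)octan-2-yl]oxirane | C1O[C@H]1[C@H](C)[C@@](C=C)(C)CC[C@@H](C)CCO[Si](C(C)C)(C(C)C)C(C)C | intermediate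
15 | trimethyl(prop-2-yn-1-yloxy)silane | C#CCO[Si](C)(C)C | starting material
16 | 1-O-trimethylsilyl ether of 17 | C[Si](C)(C)OCC#CC[C@@H](O)[C@H](C)[C@@](C=C)(C)CC[C@@H](C)CCO[Si](C(C)C)(C(C)C)C(C)C | intermediate
17 | (5R,6R,7S,10R)-7-ethenyl-6,7,10-trimethyl-12-[(triisopropylsilyl)oxy]dodec-2-yne-1,5-diol | OCC#CC[C@@H](O)[C@H](C)[C@@](C=C)(C)CC[C@@H](C)CCO[Si](C(C)C)(C(C)C)C(C)C | intermediate
18 | (2E,5R,6R,7S,10R)-7-ethenyl-6,7,10-trimethyl-2-(tributylstannyl)-12-[(triisopropylsilyl)oxy]dodec-2-ene-1,5-diol | OC/C([Sn](CCCC)(CCCC)CCCC)=C\C[C@@H](O)[C@H](C)[C@@](C=C)(C)CC[C@@H](C)CCO[Si](C(C)C)(C(C)C)C(C)C | intermediate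
19 | bromoethene (vinyl bromide) | C=CBr | starting material
20 | (2Z,5R,6R,7S,10R)-2,7-diethenyl-6,7,10-trimethyl-12-[(triisopropylsilyl)oxy]dodec-2-ene-1,5-diol | OC/C(C=C)=C\C[C@@H](O)[C@H](C)[C@@](C=C)(C)CC[C@@H](C)CCO[Si](C(C)C)(C(C)C)C(C)C | intermediate
21 | (5S,7R,8R,9S,10R,13R)-15-[(triisopropylsilyl)oxy]-19-norhalim-3-ene-7,18-diol (trans-fused; 10-H anti to C20 methyl) | OCC1=CCC[C@@H]2[C@@H]1C[C@@H](O)[C@H](C)[C@@]2(C)CC[C@@H](C)CCO[Si](C(C)C)(C(C)C)C(C)C | intermediate
22 | (3R,4R,5S,7R,8R,9S,10R,13R)-15-[(triisopropylsilyl)oxy]-3,19-cyclohalimane-7,18-diol | OC[C@]12C[C@H]1CC[C@@H]3[C@@H]2C[C@@H](O)[C@H](C)[C@@]3(C)CC[C@@H](C)CCO[Si](C(C)C)(C(C)C)C(C)C | intermediate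
23 | (3R,4R,5S,7R,8R,9S,10R,13R)-7-hydroxy-15-[(triisopropylsilyl)oxy]-3,19-cyclohalimane-18-yl acetate | CC(=O)OC[C@]12C[C@H]1CC[C@@H]3[C@@H]2C[C@@H](O)[C@H](C)[C@@]3(C)CC[C@@H](C)CCO[Si](C(C)C)(C(C)C)C(C)C | intermediate
24 | (4R,5S,7R,8R,9S,10R,13R)-7-hydroxy-15-[(triisopropylsilyl)oxy]halimane-18-yl acetate | CC(=O)OC[C@]1(C)CCC[C@@H]2[C@@H]1C[C@@H](O)[C@H](C)[C@@]2(C)CC[C@@H](C)CCO[Si](C(C)C)(C(C)C)C(C)C | intermediate
25 | (4R,5S,7R,8R,9S,10R,13R)-7,15-dihydroxyhalimane-18-yl acetate | CC(=O)OC[C@]1(C)CCC[C@@H]2[C@@H]1C[C@@H](O)[C@H](C)[C@@]2(C)CC[C@@H](C)CCO | intermediate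
26 | (4R,5S,8R,9S,10R,13R)-18-acetoxy-7-oxohalimane-15-al | CC(=O)OC[C@]1(C)CCC[C@@H]2[C@@H]1CC(=O)[C@H](C)[C@@]2(C)CC[C@@H](C)CC=O | intermediate
27 | (4R,5S,8R,9S,10R,13R)-18-acetoxy-7-oxohalimane-15-oic acid | CC(=O)OC[C@]1(C)CCC[C@@H]2[C@@H]1CC(=O)[C@H](C)[C@@]2(C)CC[C@@H](C)CC(=O)O | intermediate
28 | (4R,8R,9S,10S,13R)-18-acetoxy-7-oxohalim-5-en-15-oic acid (CNP0210381.1) | CC(=O)OC[C@]1(C)CCC[C@@H]2C1=CC(=O)[C@H](C)[C@@]2(C)CC[C@@H](C)CC(=O)O | target

**Total step count:** 19. **Longest linear sequence:** 19 steps (1 → 28); compounds 8, 15 and 19 are commercial reactants.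

**Steps most likely to fail**

1. Step 13 – poor facial selectivity at the vinyl dienophile (giving the C10 epimer), or sluggish cycloaddition of the hindered, unactivated alkene with competing decomposition at high temperature. The fallback sets out from 20 and comes back at 21. The diol is silylated (Et3SiCl, imidazole, DMF) to the bis(triethylsilyl) ether of 20 F1. This is cyclised not thermally but with a cationic monovalent rhodium catalyst ([Rh(cod)Cl]2, AgSbF6, CH2Cl2, 25–40 °C). That [4+2] runs stepwise through oxidative cyclisation of diene and alkene to a rhodacycle and reductive elimination, near room temperature, where the equatorial preference should be amplified. It gives the bis(triethylsilyl) ether of 21 F2. PPTS in MeOH at 0 °C removes both triethylsilyl groups, leaves the triisopropylsilyl ether, and returns to 21.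

2. Step 16 – cleavage of the wrong cyclopropane bond (C3–C4 or C4–C19) or stalled hydrogenolysis. The fallback sets out from 21 and comes back at 24. The primary allylic alcohol is acetylated selectively (Ac2O, pyridine, 0 °C) to the 18-O-acetate of 21 F3. Iron-hydride hydrogen-atom transfer (Fe(acac)3 with trivalent iron, PhSiH3, THF/MeOH, 25 °C) puts H on C3 and generates the tertiary C4 radical. The radical adds to formaldehyde N-(octylsulfonyl)hydrazone (from aqueous formaldehyde and octane-1-sulfonohydrazide) to give the C19 sulfonohydrazide F4. Warming in MeOH at 60 °C expels sulfinate and nitrogen and leaves the C19 methyl, giving 24. C4 is then set by substrate control (attack on the equatorial side of the trans-decalin radical is expected), so this path trades the reagent control of step 14 for one step fewer.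

3. Step 6 – loss of enantiofacial control or of ketene-acetal geometry in the boron-mediated rearrangement. The fallback sets out from 9 and comes back at 12. A classical Ireland–Claisen rearrangement (LiN(i-Pr)2, Me3SiCl, THF/DMPU, −78 → 25 °C, then dilute acid) proceeds through the (Z)-silyl ketene acetal and the same chair. It still fixes the relative C8/C9 configuration but gives acid 11 together with its (2S,3R,6R) diastereomer F5. The mixture is converted (pivaloyl chloride, Et3N; then lithiated (4S)-4-benzyl-1,3-oxazolidin-2-one, THF, −78 → 0 °C) into the N-acyl oxazolidinone of 11 F6 and the N-acyl oxazolidinone of the diastereomer F7. These differ at centres next to the auxiliary and are separated by chromatography. LiBH4 (Et2O, H2O, 0 °C) cleaves F6 reductively to alcohol 12, bypassing step 7.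

**Further compounds**

F1 | step 13 | bis(triethylsilyl) ether of 20 | CC[Si](CC)(CC)OC/C(C=C)=C\C[C@@H](O[Si](CC)(CC)CC)[C@H](C)[C@@](C=C)(C)CC[C@@H](C)CCO[Si](C(C)C)(C(C)C)C(C)C
F2 | step 13 | bis(triethylsilyl) ether of 21 | CC[Si](CC)(CC)OCC1=CCC[C@@H]2[C@@H]1C[C@@H](O[Si](CC)(CC)CC)[C@H](C)[C@@]2(C)CC[C@@H](C)CCO[Si](C(C)C)(C(C)C)C(C)C
F3 | step 16 | 18-O-acetate of 21 | CC(=O)OCC1=CCC[C@@H]2[C@@H]1C[C@@H](O)[C@H](C)[C@@]2(C)CC[C@@H](C)CCO[Si](C(C)C)(C(C)C)C(C)C
F4 | step 16 | C19 N'-(octylsulfonyl)hydrazide adduct of F3 | CCCCCCCCS(=O)(=O)NNC[C@@]1(COC(C)=O)CCC[C@@H]2[C@@H]1C[C@@H](O)[C@H](C)[C@@]2(C)CC[C@@H](C)CCO[Si](C(C)C)(C(C)C)C(C)C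
F5 | step 6 | (2S,3R,6R)-3-ethenyl-2,3,6-trimethyl-8-[(triisopropylsilyl)oxy]octanoic acid | OC(=O)[C@@H](C)[C@](C=C)(C)CC[C@@H](C)CCO[Si](C(C)C)(C(C)C)C(C)C
F6 | step 6 | (4S)-4-benzyl-3-[(2R,3S,6R)-3-ethenyl-2,3,6-trimethyl-8-(triisopropylsilyloxy)octanoyl]-1,3-oxazolidin-2-one | O=C1OC[C@H](Cc2ccccc2)N1C(=O)[C@H](C)[C@@](C=C)(C)CC[C@@H](C)CCO[Si](C(C)C)(C(C)C)C(C)C
F7 | step 6 | (4S)-4-benzyl-3-[(2S,3R,6R)-3-ethenyl-2,3,6-trimethyl-8-(triisopropylsilyloxy)octanoyl]-1,3-oxazolidin-2-one | O=C1OC[C@H](Cc2ccccc2)N1C(=O)[C@@H](C)[C@](C=C)(C)CC[C@@H](C)CCO[Si](C(C)C)(C(C)C)C(C)C
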